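**Direct plan and its weak points**

A direct plan would deprotonate (R)-oct-1-yn-3-ol A1 twice and alkylate its acetylide carbon with (7-bromoheptyl)benzene A2 to give propargylic alcohol A3. Semi-hydrogenation would give Z-allylic alcohol A4 and acetylation would give acetate A5. Last, a twofold catalytic C–H borylation with oxidation of the C–B bonds would place both phenolic oxygens on the phenyl ring.
- Weak step, the late twofold C–H oxygenation: on a monoalkylbenzene the meta and the para C–H bonds would both react, so a large part of A5 would end in a para-substituted dead end. The Z-alkene and the ionisable allylic acetate would also meet metal hydride and boron hydride species (isomerisation, hydroboration, allylic substitution).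
- Weak step, the acetylide alkylation: SN2 displacement of the unactivated primary bromide of A2 by the alkynide–alkoxide dianion of A1 would be slow, would compete with elimination and would spend the chiral alkynol A1 in excess.
- Weak point of the layout: the arene would travel as a bare phenyl group, so the whole oxygen pattern of the core would depend on the final and least selective reaction, run on the most valuable intermediate.

**Retrosynthetic overview of the new route**

- The 5-alkylbenzene-1,3-diol ring is read as a folded tetraketide, as in alkylresorcinol biosynthesis. Ring carbon C5 (the one bearing the C15 chain) is the carboxyl carbon of a C16 hydroxy-alkenoic ester; C1, C2, C3, C4 and C6 with both phenolic oxygens come from triacetic acid lactone.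
- Key disconnection: both ring bonds at C5. C4–C5 is made by Claisen acylation of the lactone dianion; C5–C6 by hydroxide opening of the 2-pyrone, aldol closure and decarboxylation. The purchased 2-pyrone ring is thereby turned into the benzene ring, the only carbocycle, near the end.
- The chain ester comes from methyl dec-9-ynoate and hexanoyl chloride: acyl Sonogashira coupling, asymmetric transfer hydrogenation of the ynone (chain stereocentre, R) and Lindlar reduction (Z-alkene).
- The design needs no C–H oxidation of a finished arene, no acetylide SN2 alkylation and no phenol protection; the allylic acetate is set last by acetylating all three hydroxyl groups and cleaving the two aryl acetates selectively.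

Key step: step 5

Remark: methyl dec-9-ynoate is taken as a catalogue compound.

**Route**

Step 1
Reactants: 1 methyl dec-9-ynoate; 2 hexanoyl chloride
Product: 3 methyl 11-oxohexadec-9-ynoate
Conditions: PdCl2(PPh3)2 (2 mol%), CuI (4 mol%), Et3N (1.2 equiv), THF, rt
Reagents that add atoms: none
Why: Acyl Sonogashira coupling (oxidative addition of the acid chloride to zerovalent palladium, transmetallation of the copper acetylide, reductive elimination) should give the ynone, the methyl ester being inert and the near-stoichiometric amine limiting conjugate addition.

Step 2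
Reactants: 3 methyl 11-oxohexadec-9-ynoate
Product: 4 methyl (11R)-11-hydroxyhexadec-9-ynoate
Conditions: Ru[(R,R)-TsNCH(Ph)CH(Ph)NH](p-cymene) (1 mol%), iPrOH, rt
Reagents that add atoms: none
Why: Noyori asymmetric transfer hydrogenation of an α,β-acetylenic ketone, in which the Ru–H/N–H pair of the (R,R)-configured divalent ruthenium catalyst should deliver hydride to the carbonyl face that gives the (R)-carbinol (the alkynyl group takes the place of the aryl group of an aryl ketone), while the triple bond and the ester are left alone.

Step 3
Reactants: 4 methyl (11R)-11-hydroxyhexadec-9-ynoate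
Product: 5 methyl (9Z,11R)-11-hydroxyhexadec-9-enoate
Conditions: H2 (1 atm), Lindlar catalyst (Pd on CaCO3, poisoned with Pb(OAc)2), quinoline, EtOAc, rt, stopped after one equivalent of H2
Reagents that add atoms: none
Why: Lindlar semi-hydrogenation, in which syn addition of one H2 on the poisoned palladium surface should give the Z-alkene without touching the C11–O bond, so that C11 keeps its configuration (descriptor still R).

Step 4
Reactants: 5 methyl (9Z,11R)-11-hydroxyhexadec-9-enoate; 6 4-hydroxy-6-methyl-2H-pyran-2-one (triacetic acid lactone)
Product: 8 4-hydroxy-6-[(10Z,12R)-12-hydroxy-2-oxoheptadec-10-en-1-yl]-2H-pyran-2-one, via dilithium pyranone dianion 7 (not isolated)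
Conditions: 6 (3.2 equiv), LiN(iPr)2 (6.6 equiv), THF, −78 → 0 °C; then 5 (1.0 equiv), 0 °C → rt; aq. HCl to pH 3
Reagents that add atoms: none
Why: Claisen-type C-acylation of a pyrone dianion (biogenetic-type polyketide chain extension), in which the second deprotonation of 6 takes place at the 6-methyl group, this carbanion is the most nucleophilic site of 7 and attacks the ester carbonyl of 5, and the excess of 7 absorbs the hydroxyl proton of 5 and the acidic CH2 of the product.

Step 5
Reactants: 8 4-hydroxy-6-[(10Z,12R)-12-hydroxy-2-oxoheptadec-10-en-1-yl]-2H-pyran-2-one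
Product: 11 5-[(8Z,10R)-10-hydroxypentadec-8-en-1-yl]benzene-1,3-diol, via triketo acid potassium salt 9 (not isolated), via resorcylic acid potassium salt 10 (not isolated)
Conditions: aq. KOH (2 M, 10 equiv), 1,4-dioxane, argon, rt → 60 °C; then aq. HCl to pH 4–5, 90 °C, until CO2 evolution ends
Reagents that add atoms: none
Why: Hydroxide adds to the lactone carbonyl of 8 and opens the 2-pyrone by acyl–oxygen cleavage to the salt of 3,5,7-triketo acid 9, whose C2 carbanion (between carboxylate and C3 ketone) adds to the C7 ketone; loss of water and enolisation give resorcylate 10, and at pH 4–5 ipso-protonation of the electron-rich ring releases CO2 and leaves 11. The closest known reaction type is the biogenetic-type conversion of 6-(2-oxoalkyl)-4-hydroxy-2-pyrones such as tetraacetic acid lactone into orsellinic acid and orcinol with aqueous alkali, the laboratory counterpart of the aldol closure and decarboxylation carried out by alkylresorcinol synthases. The benzene ring closes by a 6-(enolendo)-exo-trig aldol reaction that forms the C5–C6 bond of the resorcinol (C2–C7 of 9); together with step 4 both ring bonds at C5 are then in place, and both phenolic oxygens (the 4-hydroxyl and the ring oxygen of the pyrone) arrive at the right carbons without oxidation or protection. No stereocentre is formed; C10 of the side chain and the Z-alkene lie far from the reacting carbons and are inert to aqueous base and to pH 4–5. The regioselectivity needed (C2 onto C7, not C6 onto C1 and not the chain α-carbon C8 onto C3) is secured by the carboxylate: C1 as a carboxylate cannot accept a Claisen attack, and C2 is the only doubly activated carbon that reaches a ketone through a six-membered transition state.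

Step 6
Reactants: 11 5-[(8Z,10R)-10-hydroxypentadec-8-en-1-yl]benzene-1,3-diol
Product: 13 (8Z,10R)-1-(3,5-dihydroxyphenyl)pentadec-8-en-10-yl acetate, via triacetate 12 (not isolated)
Conditions: Ac2O (4 equiv), pyridine, DMAP (cat.), CH2Cl2, 0 °C → rt; MeOH, evaporate; then pyrrolidine (2.5 equiv), THF, 0 °C; aq. citric acid
Reagents that add atoms: acetic anhydride, CC(=O)OC(C)=O
Why: Exhaustive DMAP-catalysed O-acetylation (at oxygen, so C10 and the Z-alkene are untouched) followed by chemoselective aminolysis, in which the two aryl acetates, activated esters with phenoxide leaving groups, should be cleaved by the secondary amine far faster than the hindered secondary allylic acetate.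

**Compound list**

1 | methyl dec-9-ynoate | C#CCCCCCCCC(=O)OC | starting material
2 | hexanoyl chloride | CCCCCC(=O)Cl | starting material
3 | methyl 11-oxohexadec-9-ynoate | CCCCCC(=O)C#CCCCCCCCC(=O)OC | intermediate
4 | methyl (11R)-11-hydroxyhexadec-9-ynoate | CCCCC[C@H](C#CCCCCCCCC(=O)OC)O | intermediate
5 | methyl (9Z,11R)-11-hydroxyhexadec-9-enoate | CCCCC[C@H](/C=C\CCCCCCCC(=O)OC)O | intermediate
6 | 4-hydroxy-6-methyl-2H-pyran-2-one (triacetic acid lactone) | Cc1cc(O)cc(=O)o1 | starting material
7 | dilithium salt of 6 (4-oxide and 6-CH2 carbanion) | [CH2-]c1cc([O-])cc(=O)o1.[Li+].[Li+] | intermediate (not isolated)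
8 | 4-hydroxy-6-[(10Z,12R)-12-hydroxy-2-oxoheptadec-10-en-1-yl]-2H-pyran-2-one | CCCCC[C@H](/C=C\CCCCCCCC(=O)Cc1cc(O)cc(=O)o1)O | intermediate
9 | (15Z,17R)-17-hydroxy-3,5,7-trioxodocos-15-enoic acid, formed as its potassium salt | CCCCC[C@H](/C=C\CCCCCCCC(=O)CC(=O)CC(=O)CC(=O)O)O | intermediate (not isolated)
10 | 2,4-dihydroxy-6-[(8Z,10R)-10-hydroxypentadec-8-en-1-yl]benzoic acid, formed as its potassium salt | CCCCC[C@H](/C=C\CCCCCCCc1cc(O)cc(O)c1C(=O)O)O | intermediate (not isolated)
11 | 5-[(8Z,10R)-10-hydroxypentadec-8-en-1-yl]benzene-1,3-diol | CCCCC[C@H](/C=C\CCCCCCCc1cc(O)cc(O)c1)O | intermediate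
12 | (8Z,10R)-1-(3,5-diacetoxyphenyl)pentadec-8-en-10-yl acetate | CCCCC[C@H](/C=C\CCCCCCCc1cc(OC(C)=O)cc(OC(C)=O)c1)OC(C)=O | intermediate (not isolated)
13 | (8Z,10R)-1-(3,5-dihydroxyphenyl)pentadec-8-en-10-yl acetate | CCCCC[C@H](/C=C\CCCCCCCc1cc(O)cc(O)c1)OC(C)=O | target

**Step count and risks**

Total step count: 6. Longest linear sequence: 6 steps (1 to 13).

Steps most likely to fail:

1. Step 5 (key step). The pyrone is a dianion in alkali and may open slowly; under forcing conditions, retro-Claisen cleavage of the open polyketone chain and incomplete loss of CO2 may compete with the aldol closure. Fallback, setting out from 5 and 6 and returning at 11: the lactone is opened before the chain is attached. Mg(OMe)2 in MeOH should convert 6 into methyl 3,5-dioxohexanoate F1. Threefold deprotonation of F1 with LiN(iPr)2 in THF and acylation at its terminal methyl carbon with 5 should give methyl (15Z,17R)-17-hydroxy-3,5,7-trioxodocos-15-enoate F2. The open-chain ester F2 should close under mild aqueous base (dilute KOH, 0 °C → rt) by the same C2-to-C7 aldol reaction to methyl 2,4-dihydroxy-6-[(8Z,10R)-10-hydroxypentadec-8-en-1-yl]benzoate F3. Saponification of this robust arene with hot aq. KOH, then acidification and warming, should return 11.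

2. Step 4. Proton transfer from the α-CH2 group of the ester, or slow reaction of the poorly soluble dilithium salt 7, may outrun C-acylation, and the lithium alkoxide of 5 may start transesterification. Fallback, setting out from 5 and returning at 11 without passing through 8: pentane-2,4-dione, deprotonated twice with LiN(iPr)2 in THF to a soluble Hauser-type dianion, is acylated at a methyl carbon with 5 to give (14Z,16R)-16-hydroxyhenicos-14-ene-2,4,6-trione F4. Aqueous KOH should then close the ring by aldol addition of the C1 methyl carbanion to the C6 carbonyl (the classical diacetylacetone-to-orcinol cyclisation) and, after loss of water, give 11 with no decarboxylation stage. The unhindered methyl carbanion should be favoured over the chain α-methylene, though this selectivity would have to be confirmed.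

3. Step 6. The amine may also attack the allylic acetate, or aryl acetate cleavage may stop halfway, so that the two kinds of ester are not cleanly told apart. Fallback, setting out from 11 and returning at 13: the phenols are masked orthogonally. TBSCl (2.1 equiv) and imidazole in DMF at 0 °C should silylate the acidic phenols ahead of the secondary alcohol and give (8Z,10R)-1-[3,5-bis(tert-butyldimethylsilyloxy)phenyl]pentadec-8-en-10-ol F5. Ac2O, pyridine and DMAP should give (8Z,10R)-1-[3,5-bis(tert-butyldimethylsilyloxy)phenyl]pentadec-8-en-10-yl acetate F6. KHF2 in MeOH at rt, which cleaves aryl silyl ethers only, should then give 13.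

**Further compounds**

F1 | step 5 | methyl 3,5-dioxohexanoate | COC(=O)CC(=O)CC(C)=O
F2 | step 5 | methyl (15Z,17R)-17-hydroxy-3,5,7-trioxodocos-15-enoate | CCCCC[C@H](/C=C\CCCCCCCC(=O)CC(=O)CC(=O)CC(=O)OC)O
F3 | step 5 | methyl 2,4-dihydroxy-6-[(8Z,10R)-10-hydroxypentadec-8-en-1-yl]benzoate | CCCCC[C@H](/C=C\CCCCCCCc1cc(O)cc(O)c1C(=O)OC)O
F4 | step 4 | (14Z,16R)-16-hydroxyhenicos-14-ene-2,4,6-trione | CCCCC[C@H](/C=C\CCCCCCCC(=O)CC(=O)CC(C)=O)O
F5 | step 6 | (8Z,10R)-1-[3,5-bis(tert-butyldimethylsilyloxy)phenyl]pentadec-8-en-10-ol | CCCCC[C@H](/C=C\CCCCCCCc1cc(O[Si](C)(C)C(C)(C)C)cc(O[Si](C)(C)C(C)(C)C)c1)O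
F6 | step 6 | (8Z,10R)-1-[3,5-bis(tert-butyldimethylsilyloxy)phenyl]pentadec-8-en-10-yl acetate | CCCCC[C@H](/C=C\CCCCCCCc1cc(O[Si](C)(C)C(C)(C)C)cc(O[Si](C)(C)C(C)(C)C)c1)OC(C)=O
A1 | direct plan | (R)-oct-1-yn-3-ol | CCCCC[C@H](C#C)O
A2 | direct plan | (7-bromoheptyl)benzene | BrCCCCCCCc1ccccc1
A3 | direct plan | (10R)-1-phenylpentadec-8-yn-10-ol | CCCCC[C@H](C#CCCCCCCCc1ccccc1)O
A4 | direct plan | (8Z,10R)-1-phenylpentadec-8-en-10-ol | CCCCC[C@H](/C=C\CCCCCCCc1ccccc1)O
A5 | direct plan | (8Z,10R)-1-phenylpentadec-8-en-10-yl acetate | CCCCC[C@H](/C=C\CCCCCCCc1ccccc1)OC(C)=O
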